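## Structural features

- The target (21) is two benzene rings, A and B, joined only by one ether oxygen between C1 and C1'. There is no further ring, no chain and no stereocentre, so the molecule is achiral and the question of neighbouring stereocentres does not arise.
- Each ring carries a hydroxyl next to the ether oxygen (C6 and C6') and two bromines, but the rings differ. In ring A the bromines (C2, C4) are ortho and para to the ether oxygen and meta to the hydroxyl. In ring B (C3', C5') they are para and ortho to the hydroxyl and meta to the ether oxygen.
- Fragile points are the four aryl C–Br bonds (halogen–metal exchange, metal insertion, hydrogenolysis) and the two electron-rich phenols, which over-brominate and oxidise easily.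
- The real difficulty is the ether bond. Its oxygen on ring A sits between Br and OH, so a direct O-arylation would ask a hindered, electron-poor phenoxide to attack a bromine-rich partner and to distinguish between several C–halogen bonds.
- The key step uses the fact that C1' (ether oxygen) and C6' (hydroxyl) of ring B are adjacent. They are the two carbons of an alkyne that carries the ring A oxygen at one end and boron, a masked hydroxyl, at the other. C2'–C5' can come as four CH carbons from a 2-pyrone, and C3' and C5' can be brominated later because they are para and ortho to the C6' hydroxyl.
- The ring A pattern is that of a phenol brominated under the direction of the C1 oxygen. It must therefore be set before that oxygen is tied into the ether, with the C6 oxygen masked as a methyl ether.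

## Logic of the disconnections

**21 ⇒ 19.** The O–CH3 bond on the C6 oxygen of ring A is the last bond formed in reverse. Keeping this oxygen methylated until the end means ring A has no free hydroxyl during the late bromination. The forward step must cleave an aryl methyl ether without touching the diaryl ether or four C–Br bonds.

**19 ⇒ 17.** The C3'–Br and C5'–Br bonds are cut. Both are para and ortho to the free C6' hydroxyl, so they can be introduced by simple electrophilic substitution. The forward step must stop after two bromines and leave ring A alone, via 18.

**17 ⇒ 16.** The C6'–O bond is traced back to a C6'–B bond. Boron is what the ring-forming step can place on C6', and its oxidation is positionally exact. The demand is an oxidant that spares the aryl bromides.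

**16 ⇒ 13 + 14.** The C1'–C2' and C5'–C6' bonds are cut, and ring B falls apart into a two-carbon alkyne (13) and a four-carbon diene (14), through bridged lactone 15.
- This is the largest simplification of the plan: the hindered ether oxygen never has to be arylated, because it is already on the alkyne.
- Boron arrives on the neighbouring carbon with no regiochemical choice.
- The demand is that 13 survives the temperature at which 14 reacts.

**13 ⇒ 9 + 10.** The C(sp)–B bond is cut. The forward step is metalation of the terminal alkyne and trapping with the boron electrophile, through 11 and 12. Because ring A already carries two bromines, the base must not undergo halogen–metal exchange, so an alkyllithium is excluded and a silylamide is used.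

**9 ⇒ 6.** The second π-bond of the alkyne is removed, which leads back to an aldehyde through enolate 7 and enol triflate 8. This makes the ynol ether from an ordinary carbonyl compound with alkoxide and silylamide bases only. The demands are O-sulfonylation of an aldehyde enolate without aldol reaction, and handling of 9 in solution only.

**6 ⇒ 5 ⇒ 3 + 4.** The acetal is the protected aldehyde, and the O–CH2 bond between the ring A oxygen and the two-carbon unit is cut. Alkylation at a primary sp3 carbon is little affected by the two ortho substituents of 3, unlike an arylation.

**3 ⇒ 1.** Both ring A C–Br bonds are cut. They are ortho and para to the free hydroxyl of 1. The forward step must make the hydroxyl, not the methoxy group, direct both brominations, via 2.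

## Other disconnections considered

**Alternative 1:** Dibromoaryne annulation to a xanthenol, then excision of the bridging carbon.
- Cut: the O–C1' bond and a temporary C6'–C9 bond, where C9 is a one-carbon bridge between C6 and C6' that is later replaced by the two hydroxyls.
- Forward key step: the phenoxide of 3,5-dibromo-2-hydroxybenzaldehyde A1 would add to 3,5-dibromobenzyne A3, released by a fluoride source from 2,4-dibromo-6-(trimethylsilyl)phenyl triflate A2. The resulting aryl anion would add to the formyl group and close the pyran ring of 1,3,5,7-tetrabromo-9H-xanthen-9-ol A4 (racemic).
- In its favour: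
  - It is convergent, and both dibromo patterns arrive ready-made, so no late bromination is needed. On certainty of bromine placement it is better than the chosen plan.
  - Aryne arylation is little affected by the steric bulk of a di-ortho-substituted phenoxide, so it handles the hindered ether bond as well as the chosen plan does (equal).
  - The reaction type is about as well precedented as the pyrone cycloaddition (equal).
- Against it:
  - The usual preparation of a silylaryl triflate such as A2 goes through an aryllithium, which conflicts with two aryl bromides.
  - The intermediate aryl anion sits ortho to bromine and could expel bromide to form a second aryne.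
  - The regiochemistry of the aryne addition depends on the inductive bias of bromine, whereas the chosen key step needs no regiocontrol.
  - C9 must be cut out afterwards. Oxidation to xanthone A5 and Baeyer–Villiger ring expansion of an electron-poor tetrabrominated diaryl ketone cannot be relied on, and would still leave C9 as a carboxyl group needing a further degradation.
- Step economy: roughly eight to nine steps, no shorter than the chosen plan, and the weak steps come at the end.

**Alternative 2:** Ring B by (3+3) condensation.
- Cut: the C1'–C2' and C4'–C5' bonds.
- Forward key step: 1-(2,4-dibromo-6-methoxyphenoxy)propan-2-one A6, one alkylation away from 3 with an α-haloacetone, would condense twice under base with 2-bromopropanedial A7. This would close ring B directly as 4-bromo-2-(2,4-dibromo-6-methoxyphenoxy)phenol A8, which is the same compound as 18. One ortho-bromination and the demethylation would finish the synthesis.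
- In its favour:
  - The C6' oxygen and the C3' bromine are built in, with no boron, no oxidation and no high temperature.
  - About five steps from 1, so on step economy it is clearly better than the chosen plan.
  - Like the chosen plan it builds ring B onto the oxygen of ring A, so it avoids the hindered O-arylation equally well (equal).
- Against it:
  - The established form of this phenol synthesis uses the nitro analogue of A7. The bromo compound is an α-halo dialdehyde that exists under base as a poorly electrophilic enolate.
  - A7 offers a ketone enolate several other paths: substitution at C–Br, or furan formation of the Feist–Benary type.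
  - Both α-carbons of A6 must react, once each and in the right sense.
- Comparison: the chosen cycloaddition has no competing polar pathway and no regiochemical choice, while this condensation has several. It is shorter but mechanistically less secure.

**Alternative 3:** Fourfold bromination steered by a traceless amino group.
- Cut: all four C–Br bonds in one operation.
- Forward key step: 2-(5-amino-2-methoxyphenoxy)phenol A9 would take up four equivalents of electrophilic bromine to give 2-(3-amino-2,4-dibromo-6-methoxyphenoxy)-4,6-dibromophenol A10. The amino group at C3 steers bromine to C2 and C4, its para position being occupied by the methoxy group, while the ring B hydroxyl steers to C3' and C5'. Diazotisation and reduction would then give 19, where this plan joins the chosen route one step before 21.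
- In its favour:
  - Only long-established reaction types are used.
  - The ether is made before any bromine is present, from the unhindered 2-methoxy-5-nitrophenol A11 by SNAr on a 2-halobenzaldehyde, followed by aldehyde-to-phenol oxidation and nitro reduction.
  - About six steps in all. On step economy and on precedent it is better than the chosen plan.
  - In A10 the positions ortho and para to the ring B hydroxyl are blocked, so azo coupling during deamination is not a concern.
- Against it:
  - The para-methoxyaniline ring of A9 is easily oxidised by bromine.
  - C2 is squeezed between the amino and aryloxy groups, and C5 could take a fifth bromine.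
  - The hindered, weakly basic dibromoaniline A10 needs forcing diazotisation and brings the handling hazards of diazonium salts.
  - The director is traceless only at the cost of two extra operations (nitro reduction and deamination).
- Comparison: the chosen plan lets each ring's own oxygen direct its bromines in separate, individually checkable steps and has no nitrogen redox chemistry. Its price is three more steps and a dienophile of a kind not yet tried in this cycloaddition.

Key step: step 6

Remark on the chemistry: it is assumed that a plain second bromination of guaiacol in acid would favour the position para to the methoxy group, so an amine-mediated, ortho-first bromination is used in step 1.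

## Route

Step 1
Reactants: 1 guaiacol (2-methoxyphenol)
Product: 3 2,4-dibromo-6-methoxyphenol (4,6-dibromoguaiacol), via 2-bromo-6-methoxyphenol 2 (not isolated)
Conditions: NBS (2 × 1.03 equiv, two portions), i-Pr2NH (10 mol%), CH2Cl2, 0 °C → rt
Reagents that add atoms: N-bromosuccinimide, O=C1CCC(=O)N1Br
Why: Amine-catalysed NBS bromination (electrophilic aromatic substitution) should deliver the first bromine ortho to the hydroxyl through a hydrogen-bonded N-bromoamine–phenol pair, giving 2; the second equivalent should then enter para to the hydroxyl, the most activated site left, so that both bromines answer to the C1 oxygen and not to the methoxy group.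

Step 2
Reactants: 3 2,4-dibromo-6-methoxyphenol; 4 bromoacetaldehyde diethyl acetal (2-bromo-1,1-diethoxyethane)
Product: 5 1,5-dibromo-2-(2,2-diethoxyethoxy)-3-methoxybenzene
Conditions: K2CO3, KI (cat.), DMF, 120 °C
Reagents that add atoms: none
Why: Williamson ether synthesis; the phenoxide of 3 is hindered and weakly basic but should attack a primary sp3 carbon at this temperature with iodide as nucleophilic catalyst, and aryl bromides do not react with carbonate.

Step 3
Reactants: 5 1,5-dibromo-2-(2,2-diethoxyethoxy)-3-methoxybenzene
Product: 6 2-(2,4-dibromo-6-methoxyphenoxy)acetaldehyde
Conditions: 1 M HCl (aq), THF, 55 °C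
Reagents that add atoms: water, O
Why: Acid-catalysed acetal hydrolysis; the aryl ethers and aryl bromides are stable to dilute acid, and the aldehyde is dried and used promptly because α-aryloxy aldehydes hydrate and oxidise on standing.

Step 4
Reactants: 6 2-(2,4-dibromo-6-methoxyphenoxy)acetaldehyde
Product: 9 1,5-dibromo-2-(ethynyloxy)-3-methoxybenzene, via potassium enolate 7 (not isolated), via (Z)-enol triflate 8 (not isolated)
Conditions: KN(SiMe3)2 (1.05 equiv), THF, −78 °C; PhNTf2 (1.1 equiv), −78 → −30 °C; KOt-Bu (2.2 equiv), −78 → 0 °C; then aq. NH4Cl
Reagents that add atoms: none
Why: Enolate O-sulfonylation followed by base-induced anti elimination of triflate (the enol triflate route to ynol ethers): slow addition of 6 to the silylamide should give enolate 7, expected mainly as the chelated Z isomer, which PhNTf2 traps on oxygen as 8, and tert-butoxide then removes the vinylic hydrogen on the aryloxy-bearing carbon. Neither base undergoes bromine–metal exchange, which is why no alkyllithium is used; an E isomer of 8 would reach the same alkyne by syn or α-elimination, and 9 is kept cold in solution and used at once.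

Step 5
Reactants: 9 1,5-dibromo-2-(ethynyloxy)-3-methoxybenzene; 10 2-isopropoxy-4,4,5,5-tetramethyl-1,3,2-dioxaborolane
Product: 13 2-[(2,4-dibromo-6-methoxyphenoxy)ethynyl]-4,4,5,5-tetramethyl-1,3,2-dioxaborolane, via lithium acetylide 11 (not isolated), via lithium isopropoxyborate 12 (not isolated)
Conditions: LiN(SiMe3)2 (1.05 equiv), THF, −78 °C; 10, −78 °C; HCl·Et2O (1.05 equiv), −78 °C → rt
Reagents that add atoms: none
Why: Acetylide borylation; the acetylenic C–H is several pK units more acidic than the silylamine, so LiN(SiMe3)2 should form 11 without touching the aryl bromides, 10 adds to give the stable borate 12, and one equivalent of anhydrous HCl removes isopropoxide to release the alkynylboronate. The product is isolated without water or silica (filtration of LiCl, crystallisation) because alkynylboronates hydrolyse easily.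

Step 6
Reactants: 13 2-[(2,4-dibromo-6-methoxyphenoxy)ethynyl]-4,4,5,5-tetramethyl-1,3,2-dioxaborolane; 14 2H-pyran-2-one
Product: 16 2-[2-(2,4-dibromo-6-methoxyphenoxy)phenyl]-4,4,5,5-tetramethyl-1,3,2-dioxaborolane, via bridged lactone cycloadduct 15 (not isolated)
Conditions: 14 (4 equiv), BHT (5 mol%), mesitylene, 160 °C, Ar (open to a bubbler)
Reagents that add atoms: none
Why: Thermal Diels–Alder reaction of a 2-pyrone with an alkynylboronate followed by retro-Diels–Alder loss of CO2 is an established route to arylboronic esters, and 13 is a new member of the alkyne class. The ynol ether oxygen raises the alkyne HOMO and makes the boron-bearing carbon (future C6') the nucleophilic end, so it should bond to the electrophilic C6 of 14 while the oxygen-bearing carbon (future C1') bonds to C3, in a concerted but asynchronous (4+2) process that gives bridged lactone 15. Ring B is thus closed by an intermolecular (4+2) cycloaddition that forms both new ring bonds, C1'–C2' and C5'–C6'; the cycloreversion that expels CO2 only aromatises the ring and is irreversible, which drives the sequence. The two bridgehead centres of 15 are fixed relative to each other by the bicycle and vanish on aromatisation, so no stereocentre has to be controlled. No regioselectivity is needed because the four carbons kept from 14 are all CH and either orientation of addition gives the same 16. What is needed is that cycloaddition outruns decay of the alkyne: the aryl ynol ether has no β-hydrogen for retro-ene loss of a ketene and is shielded by two ortho substituents, and excess 14 and a radical inhibitor support this. The aryl bromides, the methyl ether and the pinacol boronate should be inert at this temperature without metal, base or water.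

Step 7
Reactants: 16 2-[2-(2,4-dibromo-6-methoxyphenoxy)phenyl]-4,4,5,5-tetramethyl-1,3,2-dioxaborolane
Product: 17 2-(2,4-dibromo-6-methoxyphenoxy)phenol
Conditions: 30% H2O2, NaOH (aq), THF, 0 °C → rt; then 1 M HCl
Reagents that add atoms: hydrogen peroxide, OO
Why: Oxidation of the aryl C–B bond by hydroperoxide with 1,2-migration of the aryl group from boron to oxygen and hydrolysis of the borate; this puts the hydroxyl exactly on C6', and aryl bromides and ethers are unaffected.

Step 8
Reactants: 17 2-(2,4-dibromo-6-methoxyphenoxy)phenol
Product: 19 2,4-dibromo-6-(2,4-dibromo-6-methoxyphenoxy)phenol, via 4-bromophenol intermediate 18 (not isolated)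
Conditions: Br2 (2.1 equiv), AcOH, rt
Reagents that add atoms: bromine, BrBr
Why: Electrophilic aromatic substitution directed by the free hydroxyl of ring B: the first bromine should enter para (C3', giving 18) and the second ortho (C5'), the other ortho position being C1'. Ring A is deactivated by two bromines and its C6 oxygen is only a methyl ether, so with two equivalents it should stay untouched.

Step 9
Reactants: 19 2,4-dibromo-6-(2,4-dibromo-6-methoxyphenoxy)phenol
Product: 21 2,4-dibromo-6-(2,4-dibromo-6-hydroxyphenoxy)phenol (target), via bis(dibromoboryl) ether 20 (not isolated)
Conditions: BBr3 (3 equiv), CH2Cl2, −78 °C → rt; then H2O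
Reagents that add atoms: none
Why: Lewis-acid cleavage of an aryl methyl ether: BBr3 coordinates the methoxy oxygen and bromide attacks the methyl group, the free phenol is borylated as well to give 20, and water hydrolyses both B–O bonds; diaryl ethers and aryl bromides are inert to BBr3.

## Compound list

1 | guaiacol (2-methoxyphenol) | COc1ccccc1O | starting material
2 | 2-bromo-6-methoxyphenol | COc1cccc(Br)c1O | intermediate
3 | 2,4-dibromo-6-methoxyphenol | COc1cc(Br)cc(Br)c1O | intermediate
4 | bromoacetaldehyde diethyl acetal (2-bromo-1,1-diethoxyethane) | CCOC(CBr)OCC | starting material
5 | 1,5-dibromo-2-(2,2-diethoxyethoxy)-3-methoxybenzene | CCOC(COc1c(Br)cc(Br)cc1OC)OCC | intermediate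
6 | 2-(2,4-dibromo-6-methoxyphenoxy)acetaldehyde | COc1cc(Br)cc(Br)c1OCC=O | intermediate
7 | potassium (Z)-2-(2,4-dibromo-6-methoxyphenoxy)ethen-1-olate | COc1cc(Br)cc(Br)c1O/C=C\[O-].[K+] | intermediate
8 | (Z)-2-(2,4-dibromo-6-methoxyphenoxy)ethenyl trifluoromethanesulfonate | COc1cc(Br)cc(Br)c1O/C=C\OS(=O)(=O)C(F)(F)F | intermediate
9 | 1,5-dibromo-2-(ethynyloxy)-3-methoxybenzene | COc1cc(Br)cc(Br)c1OC#C | intermediate
10 | 2-isopropoxy-4,4,5,5-tetramethyl-1,3,2-dioxaborolane | CC(C)OB1OC(C)(C)C(C)(C)O1 | starting material
11 | lithium (2,4-dibromo-6-methoxyphenoxy)ethynide | COc1cc(Br)cc(Br)c1OC#[C-].[Li+] | intermediate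
12 | lithium [(2,4-dibromo-6-methoxyphenoxy)ethynyl](isopropoxy)(2,3-dimethylbutane-2,3-diolato)borate | COc1cc(Br)cc(Br)c1OC#C[B-]1(OC(C)C)OC(C)(C)C(C)(C)O1.[Li+] | intermediate
13 | 2-[(2,4-dibromo-6-methoxyphenoxy)ethynyl]-4,4,5,5-tetramethyl-1,3,2-dioxaborolane | COc1cc(Br)cc(Br)c1OC#CB1OC(C)(C)C(C)(C)O1 | intermediate
14 | 2H-pyran-2-one | O=C1C=CC=CO1 | starting material
15 | 5-(2,4-dibromo-6-methoxyphenoxy)-6-(4,4,5,5-tetramethyl-1,3,2-dioxaborolan-2-yl)-2-oxabicyclo[2.2.2]octa-5,7-dien-3-one (racemic; bridgeheads fixed relative to each other by the bicycle, one enantiomer drawn) | O=C1O[C@@H]2C=C[C@H]1C(Oc3c(Br)cc(Br)cc3OC)=C2B4OC(C)(C)C(C)(C)O4 | intermediate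
16 | 2-[2-(2,4-dibromo-6-methoxyphenoxy)phenyl]-4,4,5,5-tetramethyl-1,3,2-dioxaborolane | COc1cc(Br)cc(Br)c1Oc1ccccc1B1OC(C)(C)C(C)(C)O1 | intermediate
17 | 2-(2,4-dibromo-6-methoxyphenoxy)phenol | COc1cc(Br)cc(Br)c1Oc1ccccc1O | intermediate
18 | 4-bromo-2-(2,4-dibromo-6-methoxyphenoxy)phenol | COc1cc(Br)cc(Br)c1Oc1cc(Br)ccc1O | intermediate
19 | 2,4-dibromo-6-(2,4-dibromo-6-methoxyphenoxy)phenol | COc1cc(Br)cc(Br)c1Oc1cc(Br)cc(Br)c1O | intermediate
20 | dibromo{2,4-dibromo-6-[2,4-dibromo-6-(dibromoboranyloxy)phenoxy]phenoxy}borane | BrB(Br)Oc1cc(Br)cc(Br)c1Oc1cc(Br)cc(Br)c1OB(Br)Br | intermediate
21 | 2,4-dibromo-6-(2,4-dibromo-6-hydroxyphenoxy)phenol | Oc1cc(Br)cc(Br)c1Oc1cc(Br)cc(Br)c1O | target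

## Step count and least certain steps

Total step count: 9. Longest linear sequence: 9 steps (1 → 3 → 5 → 6 → 9 → 13 → 16 → 17 → 19 → 21); 4, 10 and 14 enter as purchased reagents.

**Step 6 (key step).**
- Most likely failure: thermal oligomerisation or adventitious hydration of the push–pull alkyne before the unactivated, only moderately reactive diene captures it. Loss of boron from the product by traces of water is a second risk.
- Fallback: it sets out from 3 and returns at 17. Ring B is bought instead of built.
  - The phenoxide of 3 is joined to 2-fluorobenzaldehyde by SNAr (K2CO3, DMA, 140 °C) to give 2-(2,4-dibromo-6-methoxyphenoxy)benzaldehyde F1.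
  - Baeyer–Villiger oxidation with mCPBA in CH2Cl2 should give 2-(2,4-dibromo-6-methoxyphenoxy)phenyl formate F2, with aryl migration favoured by the ortho aryloxy donor.
  - Hydrolysis with KOH in aqueous methanol gives 17.

**Step 4.**
- Most likely failure: aldol self-condensation of the aldehyde enolate before O-sulfonylation, attack of tert-butoxide at sulfur instead of elimination, or decay of the terminal ynol ether during isolation.
- Fallback: it sets out from 3 and returns at 9. It is the classical dehydrohalogenation route to aryloxyacetylenes and again needs no alkyllithium.
  - Alkylation of 3 with excess 1,2-dibromoethane (K2CO3, MeCN, reflux) gives 1,5-dibromo-2-(2-bromoethoxy)-3-methoxybenzene F3.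
  - Elimination with KOt-Bu gives the vinyl ether 1,5-dibromo-2-(ethenyloxy)-3-methoxybenzene F4.
  - Addition of Br2 at −78 °C gives 1,5-dibromo-2-(1,2-dibromoethoxy)-3-methoxybenzene F5 (racemic, used crude).
  - Two successive dehydrobrominations with KOt-Bu lead through 1,5-dibromo-2-[(2-bromoethenyl)oxy]-3-methoxybenzene F6 to 9.

**Step 5.**
- Most likely failure: addition of HCl across the electron-rich triple bond or protodeboronation while the ester is released from borate 12. Incomplete metalation is a lesser risk.
- Fallback: it sets out from 9 and returns at 13 in one operation and makes no new compound (F0). It is a catalytic dehydrogenative C–H borylation of the terminal alkyne with pinacolborane, for example with Fe(OTf)2 and DABCO as catalyst. This avoids both the strong base and the acid.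

**Step 1.**
- Most likely failure: loss of positional control in the second bromination (entry para to the methoxy group instead of para to the hydroxyl) and over-bromination.
- Fallback: it sets out from 1 and returns at 3, with the order of entry reversed and the intermediate purified.
  - Para-bromination first (NBS, MeCN, 0 °C) gives 4-bromo-2-methoxyphenol F7, which is crystallised or distilled.
  - Amine-directed ortho-bromination (Br2, t-BuNH2, toluene, −78 °C) then gives 3.

## Further compounds

F1 | step 6 | 2-(2,4-dibromo-6-methoxyphenoxy)benzaldehyde | COc1cc(Br)cc(Br)c1Oc1ccccc1C=O
F2 | step 6 | 2-(2,4-dibromo-6-methoxyphenoxy)phenyl formate | COc1cc(Br)cc(Br)c1Oc1ccccc1OC=O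
F3 | step 4 | 1,5-dibromo-2-(2-bromoethoxy)-3-methoxybenzene | COc1cc(Br)cc(Br)c1OCCBr
F4 | step 4 | 1,5-dibromo-2-(ethenyloxy)-3-methoxybenzene | COc1cc(Br)cc(Br)c1OC=C
F5 | step 4 | 1,5-dibromo-2-(1,2-dibromoethoxy)-3-methoxybenzene (racemic) | COc1cc(Br)cc(Br)c1OC(Br)CBr
F6 | step 4 | 1,5-dibromo-2-[(2-bromoethenyl)oxy]-3-methoxybenzene (Z/E mixture) | COc1cc(Br)cc(Br)c1OC=CBr
F0 | step 5 | none | none
F7 | step 1 | 4-bromo-2-methoxyphenol | COc1cc(Br)ccc1O
A1 | alternative 1 | 3,5-dibromo-2-hydroxybenzaldehyde | O=Cc1cc(Br)cc(Br)c1O
A2 | alternative 1 | 2,4-dibromo-6-(trimethylsilyl)phenyl trifluoromethanesulfonate | C[Si](C)(C)c1cc(Br)cc(Br)c1OS(=O)(=O)C(F)(F)F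
A3 | alternative 1 | 3,5-dibromobenzyne | BrC1=CC(Br)=CC#C1
A4 | alternative 1 | 1,3,5,7-tetrabromo-9H-xanthen-9-ol (racemic) | OC1c2c(Br)cc(Br)cc2Oc2c(Br)cc(Br)cc21
A5 | alternative 1 | 1,3,5,7-tetrabromo-9H-xanthen-9-one | O=C1c2c(Br)cc(Br)cc2Oc2c(Br)cc(Br)cc21
A6 | alternative 2 | 1-(2,4-dibromo-6-methoxyphenoxy)propan-2-one | COc1cc(Br)cc(Br)c1OCC(C)=O
A7 | alternative 2 | 2-bromopropanedial | O=CC(Br)C=O
A8 | alternative 2 | 4-bromo-2-(2,4-dibromo-6-methoxyphenoxy)phenol | COc1cc(Br)cc(Br)c1Oc1cc(Br)ccc1O
A9 | alternative 3 | 2-(5-amino-2-methoxyphenoxy)phenol | COc1ccc(N)cc1Oc1ccccc1O
A10 | alternative 3 | 2-(3-amino-2,4-dibromo-6-methoxyphenoxy)-4,6-dibromophenol | COc1cc(Br)c(N)c(Br)c1Oc1cc(Br)cc(Br)c1O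
A11 | alternative 3 | 2-methoxy-5-nitrophenol | COc1ccc(cc1O)[N+](=O)[O-]
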